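**Retrosynthetic overview**

1. The C2-symmetric 1,4-dioxane (C6–O–C7′ and C7–O–C6′) is cut into two molecules of the 6α,7α-epoxide 14. Each C7 is p-methoxybenzylic (para to the C12 methoxy group), so head-to-tail opening with inversion at C7 builds the central ring last.
2. Epoxide 14 comes from styrene 13 (α-face epoxidation), and 13 from ketone 11 (sugiol methyl ether) by reduction and dehydration.
3. Ring B of 11 is closed by the C6–C7 bond in a 6-endo cyclisation of the aroyl radical of aldehyde 10 onto the exocyclic C5=C6 methylene (radical hydroacylation). The enabling feature: C7 sits as a formyl carbon on C8, ortho to the C9–C10 bond, and C5=C6 is flanked by the quaternary carbons C4 and C10. The alkene therefore has no allylic hydrogen, only C6 is open to attack, and the axial C10 methyl steers hydrogen delivery to the α face of C5.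
4. Aldehyde 10 comes from ketone 6 by bromination at C8 (para to the methoxy group), methylenation of the C5 carbonyl and formylation. Ketone 6 comes from asymmetric α-arylation of 2,2,6-trimethylcyclohexanone 5 with aryl bromide 4 (C9–C10 bond, C10 stereocentre).
5. Ring order: ring C (from 1) and ring A (from 5) are joined in step 3, ring B closes in step 7, the oxirane in step 9 and the dioxane in step 10.

Key step: step 7

Remark: abietane numbering and α/β face descriptors are used for the tricyclic compounds and for the corresponding atoms of their precursors. Both halves of the target are (5S,6R,7R,10S), with a 6α- and a 7β-oxygen.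

Assumption: the sense of induction of the chiral bisphosphine in step 3 is taken by analogy with palladium-catalysed arylations of α-methyl cyclic ketones; if the antipode of 6 were to result, the enantiomeric ligand is used.

**Route**

Step 1
Reactants: 1 methyl 4-bromo-2-methoxybenzoate
Product: 3 2-(4-bromo-2-methoxyphenyl)propan-2-ol, via methyl ketone 2 (not isolated)
Conditions: MeMgBr (3.0 equiv), THF, 0 °C to rt; aq. NH4Cl
Reagents that add atoms: methylmagnesium bromide, C[Mg]Br
Why: Double Grignard addition to the ester through the methyl ketone should give the tertiary benzylic alcohol, the aryl bromide being inert to MeMgBr at this temperature, and no stereocentre is formed.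

Step 2
Reactants: 3 2-(4-bromo-2-methoxyphenyl)propan-2-ol
Product: 4 4-bromo-2-methoxy-1-(propan-2-yl)benzene
Conditions: Et3SiH (2.5 equiv), CF3CO2H, CH2Cl2, 0 °C to rt
Reagents that add atoms: none
Why: Ionic hydrogenation, in which the acid ionises the tertiary benzylic alcohol to a cation stabilised by the ortho methoxy group and the silane delivers hydride, while the aryl bromide is untouched.

Step 3
Reactants: 4 4-bromo-2-methoxy-1-(propan-2-yl)benzene, 5 2,2,6-trimethylcyclohexan-1-one (racemic, 1.5 equiv)
Product: 6 (2R)-2-[3-methoxy-4-(propan-2-yl)phenyl]-2,6,6-trimethylcyclohexan-1-one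
Conditions: Pd(dba)2 (5 mol %), (R)-DIFLUORPHOS (6 mol %), NaOt-Bu (1.5 equiv), toluene, 70 °C
Reagents that add atoms: none
Why: Palladium-catalysed asymmetric α-arylation of a ketone enolate, in which 5 has a single α-hydrogen (the other α-carbon is quaternary), the chiral bisphosphine on the arylpalladium enolate sets the quaternary centre (C10 of the target) in the C–C reductive elimination, and the product has no α-hydrogen left and cannot racemise.

Step 4
Reactants: 6 (2R)-2-[3-methoxy-4-(propan-2-yl)phenyl]-2,6,6-trimethylcyclohexan-1-one
Product: 7 (2R)-2-[2-bromo-5-methoxy-4-(propan-2-yl)phenyl]-2,6,6-trimethylcyclohexan-1-one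
Conditions: NBS (1.05 equiv), MeCN, 0 °C to rt, dark
Reagents that add atoms: N-bromosuccinimide, O=C1CCC(=O)N1Br
Why: Electrophilic aromatic bromination should go para to the methoxy group (C8), since one ortho position carries the isopropyl group and the other lies between two substituents, and the ketone has no enolisable hydrogen.

Step 5
Reactants: 7 (2R)-2-[2-bromo-5-methoxy-4-(propan-2-yl)phenyl]-2,6,6-trimethylcyclohexan-1-one
Product: 8 1-bromo-4-methoxy-5-(propan-2-yl)-2-[(1S)-1,3,3-trimethyl-2-methylidenecyclohexyl]benzene
Conditions: Cp2TiMe2 (3 equiv), toluene, 75 °C, dark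
Reagents that add atoms: dimethyltitanocene (Petasis reagent), C[Ti](C)(C1C=CC=C1)C1C=CC=C1
Why: Petasis methylenation through Cp2Ti=CH2 (cycloaddition to the carbonyl and cycloreversion) is non-basic, suits hindered non-enolisable ketones and tolerates the aryl bromide, and the quaternary stereocentre is not involved.

Step 6
Reactants: 8 1-bromo-4-methoxy-5-(propan-2-yl)-2-[(1S)-1,3,3-trimethyl-2-methylidenecyclohexyl]benzene
Product: 10 4-methoxy-5-(propan-2-yl)-2-[(1S)-1,3,3-trimethyl-2-methylidenecyclohexyl]benzaldehyde, via aryllithium 9 (not isolated)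
Conditions: n-BuLi (1.1 equiv), THF, −78 °C; DMF (3 equiv), −78 to 0 °C; aq. NH4Cl
Reagents that add atoms: N,N-dimethylformamide, CN(C)C=O; n-butyllithium, [Li]CCCC (lithium of intermediate 9 only)
Why: Bromine–lithium exchange followed by Bouveault formylation places the C7 carbon on C8, and the alkene, which has no allylic hydrogen, is inert to the base.

Step 7
Reactants: 10 4-methoxy-5-(propan-2-yl)-2-[(1S)-1,3,3-trimethyl-2-methylidenecyclohexyl]benzaldehyde
Product: 11 (5S,10S)-12-methoxyabieta-8,11,13-trien-7-one (sugiol methyl ether)
Conditions: t-C12H25SH (10 mol %), di-tert-butyl hyponitrite (2 × 5 mol %), 1,4-dioxane (0.05 M), 60 °C, argon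
Reagents that add atoms: none
Why: A thiyl radical abstracts the aldehyde hydrogen of 10 (polarity-reversal catalysis), the σ-aroyl radical at C7 adds to the CH2 terminus C6 of the exocyclic alkene, and the tertiary C5 radical takes hydrogen back from the thiol, so the chain turns the aldehyde into the ketone by isomerisation (intramolecular radical hydroacylation). The closest known reaction types are the thiol-catalysed radical-chain hydroacylation of alkenes by aldehydes, including cyclisations of alkenals, and the 6-endo cyclisation of ortho-alkenyl aroyl radicals made from selenoesters. Ring B closes in the 6-endo-trig mode, because 5-exo attack would have to create a quaternary C5 between the quaternary carbons C4 and C10, and any 5-exo adduct would ring-expand to the same tertiary radical by 1,2-acyl shift. The new stereocentre C5 is controlled by C10: the β face of the planar C5 radical is screened by the axial C10 methyl and the β methyl on C4, so the thiol should deliver hydrogen to the α face and give the trans A/B fusion (5S). The step needs addition at C6 rather than C5, chain transfer faster than 1,2-aryl (neophyl) shift of the C5 radical, and no loss of CO; the fully substituted C5, the fast hydrogen donation by the thiol and the strength of the aryl–CO bond secure these. C10 is quaternary and is not touched.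

Step 8
Reactants: 11 (5S,10S)-12-methoxyabieta-8,11,13-trien-7-one
Product: 13 (5S,10S)-12-methoxyabieta-6,8,11,13-tetraene (6,7-dehydroferruginol methyl ether), via benzylic alcohol 12 (not isolated)
Conditions: LiAlH4 (1.0 equiv), THF, 0 °C; aq. work-up; then p-TsOH·H2O (5 mol %), toluene, 80 °C
Reagents that add atoms: none
Why: Hydride reduction of the aryl ketone and acid-catalysed E1 dehydration of the p-methoxybenzylic alcohol should give the conjugated C6=C7 styrene, the C7 configuration of 12 being irrelevant and C5 (not α to the carbonyl) being unaffected.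

Step 9
Reactants: 13 (5S,10S)-12-methoxyabieta-6,8,11,13-tetraene
Product: 14 (5S,6R,7S,10S)-6α,7α-epoxy-12-methoxyabieta-8,11,13-triene
Conditions: DMDO (1.2 equiv, acetone solution), CH2Cl2, −20 to 0 °C; evaporated cold and used at once
Reagents that add atoms: dimethyldioxirane, CC1(C)OO1
Why: Epoxidation with the neutral dioxirane should occur on the α face, because the β face of the C6=C7 bond is screened by the axial C10 methyl and the β methyl on C4, which sets C6 (R) and C7 (S) without acid that would open the labile p-methoxyaryl oxirane.

Step 10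
Reactants: 14 (5S,6R,7S,10S)-6α,7α-epoxy-12-methoxyabieta-8,11,13-triene (two molecules)
Product: 15 the target, C2-symmetric 1,4-dioxane made of two (5S,6R,7R,10S)-12-methoxyabieta-8,11,13-triene units joined C6α–O–C7′β and C7β–O–C6′α
Conditions: camphorsulfonic acid (2 mol %), 4 Å MS, CH2Cl2 (0.5 M), −40 to 0 °C; Et3N quench
Reagents that add atoms: none
Why: Acid-catalysed head-to-tail cyclodimerisation of an aryl epoxide to a 1,4-dioxane, in which the oxirane oxygen of a second molecule opens the protonated epoxide at the p-methoxybenzylic C7 from the β face and the 6α-oxygen set free closes the six-membered ring on C7 of the oxonium partner in the same way, so that both C7 centres are inverted (7α to 7β), both C6–O bonds are retained and, 14 being a single enantiomer, only the homochiral C2-symmetric dimer can form.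

**Compound list**

1 | methyl 4-bromo-2-methoxybenzoate | COC(=O)c1ccc(Br)cc1OC | starting material
2 | 1-(4-bromo-2-methoxyphenyl)ethan-1-one (forms and reacts on in step 1) | CC(=O)c1ccc(Br)cc1OC | intermediate
3 | 2-(4-bromo-2-methoxyphenyl)propan-2-ol | CC(C)(O)c1ccc(Br)cc1OC | intermediate
4 | 4-bromo-2-methoxy-1-(propan-2-yl)benzene | CC(C)c1ccc(Br)cc1OC | intermediate
5 | 2,2,6-trimethylcyclohexan-1-one (racemic) | CC1CCCC(C)(C)C1=O | starting material
6 | (2R)-2-[3-methoxy-4-(propan-2-yl)phenyl]-2,6,6-trimethylcyclohexan-1-one | CC1(C)CCC[C@](C)(c2ccc(C(C)C)c(OC)c2)C1=O | intermediate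
7 | (2R)-2-[2-bromo-5-methoxy-4-(propan-2-yl)phenyl]-2,6,6-trimethylcyclohexan-1-one | CC1(C)CCC[C@](C)(c2cc(OC)c(C(C)C)cc2Br)C1=O | intermediate
8 | 1-bromo-4-methoxy-5-(propan-2-yl)-2-[(1S)-1,3,3-trimethyl-2-methylidenecyclohexyl]benzene | CC1(C)CCC[C@](C)(c2cc(OC)c(C(C)C)cc2Br)C1=C | intermediate
9 | {4-methoxy-5-(propan-2-yl)-2-[(1R)-1,3,3-trimethyl-2-methylidenecyclohexyl]phenyl}lithium (same spatial arrangement as 8; the descriptor changes by priority only) | CC1(C)CCC[C@](C)(c2cc(OC)c(C(C)C)cc2[Li])C1=C | intermediate
10 | 4-methoxy-5-(propan-2-yl)-2-[(1S)-1,3,3-trimethyl-2-methylidenecyclohexyl]benzaldehyde | CC1(C)CCC[C@](C)(c2cc(OC)c(C(C)C)cc2C=O)C1=C | intermediate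
11 | (5S,10S)-12-methoxyabieta-8,11,13-trien-7-one (sugiol methyl ether) | COc1cc2c(cc1C(C)C)C(=O)C[C@H]1C(C)(C)CCC[C@]21C | intermediate
12 | (5S,10S)-12-methoxyabieta-8,11,13-trien-7-ol (C7 epimers) | COc1cc2c(cc1C(C)C)C(O)C[C@H]1C(C)(C)CCC[C@]21C | intermediate
13 | (5S,10S)-12-methoxyabieta-6,8,11,13-tetraene | COc1cc2c(cc1C(C)C)C=C[C@H]1C(C)(C)CCC[C@]21C | intermediate
14 | (5S,6R,7S,10S)-6α,7α-epoxy-12-methoxyabieta-8,11,13-triene | COc1cc2c(cc1C(C)C)[C@@H]1O[C@@H]1[C@H]1C(C)(C)CCC[C@]21C | intermediate
15 | target: head-to-tail 1,4-dioxane dimer, each half (5S,6R,7R,10S)-12-methoxyabieta-8,11,13-triene-6α,7β-diyl | COc1cc2c(cc1C(C)C)[C@H]1O[C@H]3[C@H](O[C@@H]1[C@H]1C(C)(C)CCC[C@]21C)c1cc(C(C)C)c(OC)cc1[C@@]1(C)CCCC(C)(C)[C@H]31 | target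

**Step count**

Total steps: 10. Longest linear sequence: 10 steps (1 to 15); ketone 5 enters at step 3.

**Steps most likely to fail**

Step 10. In a homochiral dimer the two O–C6–C7–O torsions at the ring fusions have the same sign, so the central dioxane cannot be a chair (trans-anti-trans array) and the product must form under kinetic control. What may go wrong: full ionisation of the C7–O bond before the second oxygen arrives, followed by capture of the p-methoxybenzyl cation on the α face, would give cis-fused, all-chair dimers. A 1,2-hydride shift from C6 to C7 (Meinwald rearrangement) would give the C6 ketone. The fallback builds the two C7–O bonds one at a time by SN2 chemistry. It sets out from alkene 13 and epoxide 14 and returns at 15. Alkene 13 is dihydroxylated on the α face (OsO4 cat., N-methylmorpholine N-oxide, acetone/water) to the 6α,7α-diol F1. The less hindered benzylic hydroxyl is silylated (t-BuMe2SiCl, imidazole, DMF) to give the 7-silyl ether F2. The sodium alkoxide of F2 (NaH, DMF, 60 °C) opens epoxide 14 at C7 with inversion to the hydroxy ether F3. Bu4NF removes the silyl group to give the diol F4. Intramolecular Mitsunobu etherification (PPh3, diisopropyl azodicarboxylate, THF) then displaces the activated benzylic 7α-hydroxyl by the 6α-hydroxyl of the other half with inversion and closes the dioxane of 15.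

Step 7. What may go wrong: slow abstraction of the aldehyde hydrogen of the hindered, electron-rich aryl aldehyde, so that the chain is short; loss of the thiol by thiol–ene addition to the alkene; or hydrogen delivery to the β face of the C5 radical. The fallback makes the same aroyl radical from a selenoester; it sets out from aldehyde 10 and returns at 11. Pinnick oxidation (NaClO2, NaH2PO4, 2-methylbut-2-ene, t-BuOH/water) gives the benzoic acid F5. Diphenyl diselenide and PBu3 in THF convert it into the Se-phenyl selenoester F6. Slow addition of (Me3Si)3SiH with azobisisobutyronitrile in benzene at 80 °C should then give 11 by the same 6-endo cyclisation and α-face reduction.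

Step 5. What may go wrong: no reaction of the titanium methylidene with a carbonyl group flanked by two quaternary carbons and an ortho-bromoaryl group, with thermal decay of the reagent instead. The fallback replaces carbonyl olefination by addition and elimination; it sets out from ketone 7 and returns at 8. MeLi with CeCl3 in THF at −78 °C adds to the carbonyl group to give the tertiary carbinol F7. Syn elimination with the Burgess reagent in toluene at 80 °C can only take a hydrogen of the new methyl group and should give the exocyclic alkene 8.

**Further compounds**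

F1 | step 10 | (5S,6R,7S,10S)-12-methoxyabieta-8,11,13-triene-6α,7α-diol | COc1cc2c(cc1C(C)C)[C@H](O)[C@H](O)[C@H]1C(C)(C)CCC[C@]21C
F2 | step 10 | (5S,6R,7S,10S)-7α-(tert-butyldimethylsilyloxy)-12-methoxyabieta-8,11,13-trien-6α-ol | COc1cc2c(cc1C(C)C)[C@H](O[Si](C)(C)C(C)(C)C)[C@H](O)[C@H]1C(C)(C)CCC[C@]21C
F3 | step 10 | hydroxy ether: the 6α-oxygen of the silyl ether half bonded to C7β of a second half that carries a free 6α-hydroxyl | COc1cc2c(cc1C(C)C)[C@H](O[Si](C)(C)C(C)(C)C)[C@H](O[C@@H]3c4cc(C(C)C)c(OC)cc4[C@@]4(C)CCCC(C)(C)[C@@H]4[C@H]3O)[C@H]1C(C)(C)CCC[C@]21C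
F4 | step 10 | diol: F3 without the silyl group (7α-hydroxyl on one half, 6α-hydroxyl on the other) | COc1cc2c(cc1C(C)C)[C@H](O)[C@H](O[C@@H]3c4cc(C(C)C)c(OC)cc4[C@@]4(C)CCCC(C)(C)[C@@H]4[C@H]3O)[C@H]1C(C)(C)CCC[C@]21C
F5 | step 7 | 4-methoxy-5-(propan-2-yl)-2-[(1S)-1,3,3-trimethyl-2-methylidenecyclohexyl]benzoic acid | CC1(C)CCC[C@](C)(c2cc(OC)c(C(C)C)cc2C(=O)O)C1=C
F6 | step 7 | Se-phenyl 4-methoxy-5-(propan-2-yl)-2-[(1S)-1,3,3-trimethyl-2-methylidenecyclohexyl]benzenecarboselenoate | CC1(C)CCC[C@](C)(c2cc(OC)c(C(C)C)cc2C(=O)[Se]c2ccccc2)C1=C
F7 | step 5 | (2R)-2-[2-bromo-5-methoxy-4-(propan-2-yl)phenyl]-1,2,6,6-tetramethylcyclohexan-1-ol (C1 epimers) | CC1(C)CCC[C@](C)(c2cc(OC)c(C(C)C)cc2Br)C1(C)O
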